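Numbering and enabling feature: the six-membered lactone O1–C2(=O)–C3=C4(OMe)–C5–C6 is fused along C5–C6 to the cyclobutane C5–C6–C8–C7 (styryl on C6, aryl on C7, pyranone on C8; α is the face of O1, β the other face). O1, C4 and the C7 aryl all stand on the α face of the contiguous carbons C6, C5 and C7. C5–C4 and C7–aryl are therefore two cis bonds on neighbouring carbons, and one syn aryl-metalation of a C5=C7 cyclobutene, relayed into an acyl tether hanging from O1, can make both.
Retrosynthetic cuts, in order: silyl groups; pyranone ring (C8–CO2H plus a C4 acetoacetate unit); styryl C=C (olefination of a lactol on C6); C7–aryl and C4–C5 together; O1–C2 (malonylation); C6–O1 (enolate hydroxylation); cyclobutene ([2+2]).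
The two β carbons (future styryl and pyranone attachment points) pass through the key step tied as a γ-lactone bridge C6–C(=O)–O–CH2–C8. The resulting bicyclo[3.2.0]heptene cannot open conrotatorily, exposes only its α (convex) face and makes β-acyloxy elimination costly. A monocyclic cyclobutene already carrying styryl, acyloxy and pyranone groups would be expected to ring-open near room temperature.
Forward ring order: cyclobutene, γ-lactone clamp, six-membered lactone (key step), clamp opened, pyranone last.
Stereochemistry: C6 and C8 (absolute) come from alkaloid-mediated desymmetrisation of the meso anhydride, C6–O from hydroxylation with retention enforced by the ring fusion, C5 and C7 from syn addition on the convex face, and the E alkene from the Horner–Wadsworth–Emmons step.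

Key step: step 7

Assumption: quinine is taken to guide methanol to the carbonyl on C8 (giving 4); should the sense prove opposite, its pseudoenantiomer quinidine serves in the same protocol. TIPS = triisopropylsilyl.

Step 1
Reactants: 1 maleic anhydride; 2 acetylene
Product: 3 meso-(1R,5S)-3-oxabicyclo[3.2.0]hept-6-ene-2,4-dione (cis-cyclobut-3-ene-1,2-dicarboxylic anhydride)
Conditions: hν (medium-pressure Hg lamp, Pyrex), acetophenone (sensitiser), C2H2-saturated EtOAc, −40 °C
Reagents that add atoms: none
Why: Triplet-sensitised [2+2] photocycloaddition of an alkyne to maleic anhydride, in which the five-membered ring can only become cis-fused, so the two new centres (C6, C8) arise as the meso pair.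

Step 2
Reactants: 3 meso anhydride
Product: 4 (1S,2R)-2-(methoxycarbonyl)cyclobut-3-ene-1-carboxylic acid (acid on C6, ester on C8, cis)
Conditions: quinine (1.1 equiv), MeOH (3 equiv), PhMe, −55 °C; dilute HCl wash
Reagents that add atoms: methanol, CO
Why: Cinchona-alkaloid-mediated desymmetrising methanolysis of a cyclic meso anhydride, in which the alkaloid guides methanol to one of the two enantiotopic carbonyl groups and thereby fixes the absolute configuration of C6 and C8 for the whole route.

Step 3
Reactants: 4 half ester
Product: 6 (1S,5R)-3-oxabicyclo[3.2.0]hept-6-en-2-one (C=O on C6, OCH2 on C8), via hydroxy acid 5 (not isolated)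
Conditions: LiBEt3H (3.2 equiv), THF, −78 °C to rt; then 2 M HCl, rt
Reagents that add atoms: none
Why: Chemoselective hydride reduction of the ester next to the inert lithium carboxylate followed by acid-induced lactonisation, a standard conversion of such half esters, which touches neither stereocentre and succeeds because the two side chains are cis.

Step 4
Reactants: 6 bicyclic lactone
Product: 8 (1R,5S)-1-hydroxy-3-oxabicyclo[3.2.0]hept-6-en-2-one (OH on C6, α), via potassium enolate 7 (not isolated)
Conditions: KN(SiMe3)2 (1.1 equiv), THF, −78 °C; 2-(phenylsulfonyl)-3-phenyloxaziridine (1.3 equiv), −78 °C; AcOH quench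
Reagents that add atoms: 2-(phenylsulfonyl)-3-phenyloxaziridine, O=S(=O)(c1ccccc1)N1OC1c1ccccc1 (oxygen); KN(SiMe3)2, C[Si](C)(C)[N-][Si](C)(C)C.[K+] (potassium of 7 only)
Why: Enolate hydroxylation with an N-sulfonyloxaziridine, for which C6–H is the only proton α to a carbonyl group and oxygen has to enter with retention because the bicyclo[3.2.0] skeleton tolerates only a cis ring fusion, so the new C6–O bond lies trans to the CH2 on C8.

Step 5
Reactants: 8 hydroxy lactone; 9 methyl malonyl chloride (methyl 3-chloro-3-oxopropanoate)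
Product: 10 methyl (1R,5S)-2-oxo-3-oxabicyclo[3.2.0]hept-6-en-1-yl propanedioate (cyclobutenyl methyl malonate, malonyloxy on C6 α, lactone bridge β)
Conditions: pyridine (3 equiv), DMAP (0.1 equiv), CH2Cl2, 0 °C to rt
Reagents that add atoms: none
Why: Pyridine/DMAP-mediated O-acylation with a malonyl chloride, a reagent reactive enough (acylpyridinium or ketene pathway) for tertiary α-hydroxy esters, under a base too weak to start a Dieckmann closure on the neighbouring lactone carbonyl, and no stereocentre is touched.

Step 6
Reactants: 11 4-hydroxyphenylboronic acid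
Product: 12 4-(triisopropylsilyloxy)phenylboronic acid
Conditions: i-Pr3SiCl (1.2 equiv), imidazole, DMF, rt; aqueous work-up
Reagents that add atoms: chlorotriisopropylsilane, CC(C)[Si](Cl)(C(C)C)C(C)C
Why: Standard imidazole-promoted silylation of the phenol, any B–O–Si bond being hydrolysed on work-up, and the bulky silyl group is chosen because it outlasts K2CO3, phosphonate carbanion and DBU later on.

Step 7
Reactants: 10 cyclobutenyl methyl malonate; 12 arylboronic acid
Product: 14 tricyclic keto bis-lactone (cyclobutane C5–C6–C8–C7 with the 2,4-dioxotetrahydropyran ring O1–C2–C3–C4 fused at C6–C5 and the 4-TIPSO-phenyl group on C7 all α; bridge C6–C(=O)–O–CH2–C8 β), via cyclobutylrhodium alkyl 13 (not isolated)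
Conditions: [Rh(OH)(cod)]2 (5 mol %), 12 (2 equiv), KHCO3 (1.5 equiv), 4 Å sieves, 1,4-dioxane, 50 °C; cold 0.5 M HCl work-up
Reagents that add atoms: [Rh(OH)(cod)]2, [OH-].[OH-].[Rh+].[Rh+].C1=CCCC=CCC1.C1=CCCC=CCC1 (rhodium of 13 only)
Why: Proposed new method: transmetalation from 12 to the hydroxo complex gives an aryl complex of monovalent rhodium that inserts the strained C5=C7 bond in a syn fashion (aryl to C7, metal to C5) to give 13, whose C5–Rh bond adds to the distal methyl ester carbonyl C4 and expels methoxide, and the Rh–OMe species re-enters transmetalation, so that no proton is needed for turnover. The closest known reaction types are the rhodium-catalysed carbometalation of cyclobutenes with arylboronic acids and the rhodium-catalysed arylative cyclisations in which an organorhodium formed from an alkyne or a strained alkene ends by attacking a tethered ester or nitrile, but the two have not been joined on a cyclobutene. The six-membered keto lactone closes in the 6-exo-trig mode (C5 attacks C4, the carbonyl oxygen staying outside the ring). C7 and C5 are both set by the syn addition to the convex α face of the bicyclo[3.2.0]heptene, the face that bears the malonyloxy group and H8, and carbonyl insertion proceeds with retention at C5, so that aryl, C4 and O1 end up cis and the new ring fusion is cis. The required regioselectivity (aryl to the distal C7, metal beside the oxygenated C6) rests on the usual bias of allylic esters in aryl-metal insertions, on coordination of rhodium by the malonate carbonyl groups and on the smaller neighbour (H8) at C7. Chemoselectivity for acylation rests on 13 having no syn β-hydrogen (C6 is quaternary, H7 is anti), on the strained bicyclo[3.2.0]hept-1(7)-ene that a syn β-acyloxy elimination would have to create, on a nearly aprotic medium and on KHCO3, which binds the strongly acidic enolic product but is too weak to deprotonate the malonate CH2.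

Step 8
Reactants: 14 keto bis-lactone
Product: 15 4-methoxy enol ether of 14 (C3=C4–OMe; all four ring centres as in 14)
Conditions: Me2SO4 (1.1 equiv), K2CO3, acetone, rt
Reagents that add atoms: dimethyl sulfate, COS(=O)(=O)OC
Why: O-Methylation of the enol (4-hydroxy-5,6-dihydropyran-2-one) tautomer with a hard electrophile and K2CO3, the usual way to 4-methoxy-5,6-dihydropyran-2-ones, with C5 held in place by the cis ring fusion.

Step 9
Reactants: 15 methoxy bis-lactone
Product: 16 lactol (bridge now C6–CH(OH)–O–CH2–C8, anomeric mixture; six-membered lactone intact)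
Conditions: i-Bu2AlH (1.1 equiv), CH2Cl2, −78 °C; aq. KNaC4H4O6
Reagents that add atoms: none
Why: Low-temperature partial reduction of a lactone to the lactol, selective because the saturated α-acyloxy γ-lactone is much more electrophilic than the push–pull 4-methoxy-enoate lactone (a vinylogous carbonate), and the new anomeric centre is lost in step 12.

Step 10
Reactants: 17 4-hydroxybenzyl alcohol
Product: 18 diethyl (4-hydroxybenzyl)phosphonate
Conditions: P(OEt)3 (neat, 3 equiv), 145 °C, EtOH distilled off
Reagents that add atoms: triethyl phosphite, CCOP(OCC)OCC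
Why: Michaelis–Arbuzov-type phosphonylation, known for p-hydroxybenzylic alcohols, which ionise on heating and are captured by the phosphite with loss of ethanol.

Step 11
Reactants: 18 hydroxybenzylphosphonate
Product: 19 diethyl [4-(triisopropylsilyloxy)benzyl]phosphonate
Conditions: i-Pr3SiCl, imidazole, DMF, rt
Reagents that add atoms: chlorotriisopropylsilane, CC(C)[Si](Cl)(C(C)C)C(C)C
Why: Standard imidazole-promoted silylation of the only hydroxyl group present.

Step 12
Reactants: 16 lactol; 19 phosphonate
Product: 21 styryl alcohol (2-oxabicyclo[4.2.0]oct-4-en-3-one core with (E)-4-TIPSO-styryl on C6 β, CH2OH on C8 β, 4-TIPSO-phenyl on C7 α), via phosphonate carbanion 20 (not isolated)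
Conditions: 19 (3 equiv), KN(SiMe3)2 (3 equiv), THF, −78 to 0 °C; then 16, 0 °C to rt
Reagents that add atoms: KN(SiMe3)2, C[Si](C)(C)[N-][Si](C)(C)C.[K+] (potassium of 20 only)
Why: Horner–Wadsworth–Emmons olefination of a lactol through its ring-opened tautomer, in which the aryl-stabilised carbanion gives the E alkene and the reacting carbon sits on quaternary C6, so nothing can epimerise.

Step 13
Reactants: 21 styryl alcohol
Product: 22 C8 carboxylic acid
Conditions: TEMPO (0.2 equiv), PhI(OAc)2 (2.5 equiv), MeCN/H2O, rt
Reagents that add atoms: water, O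
Why: Oxoammonium-catalysed oxidation of a primary alcohol to the carboxylic acid in aqueous medium, mild and nearly neutral, so that C8 is not epimerised and the silyl ethers, enol ether and styrene survive.

Step 14
Reactants: 23 methyl acetoacetate
Product: 24 1-methoxy-1,3-bis(trimethylsilyloxy)buta-1,3-diene (ketene acetal geometry inconsequential)
Conditions: Me3SiOTf (2.2 equiv), Et3N (2.5 equiv), Et2O, 0 °C to rt
Reagents that add atoms: trimethylsilyl trifluoromethanesulfonate, C[Si](C)(C)OS(=O)(=O)C(F)(F)F
Why: Double O-silylation of a β-keto ester with Me3SiOTf/Et3N, the direct route to 1,3-bis(silyloxy)dienes.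

Step 15
Reactants: 22 acid; 24 bis(silyloxy)diene
Product: 26 methyl 3,5-dioxopentanoate carried on C8 (C8–C(=O)CH2C(=O)CH2CO2Me), via acid chloride 25 (not isolated)
Conditions: 1-chloro-N,N,2-trimethylpropenylamine (1.2 equiv), CH2Cl2, 0 °C; then 24 (2 equiv), −78 °C to rt; H2O work-up
Reagents that add atoms: 1-chloro-N,N,2-trimethylpropenylamine, CC(C)=C(Cl)N(C)C (chlorine of 25 only)
Why: Neutral conversion of the acid into its chloride with an α-chloroenamine followed by γ-selective C-acylation of the bis(silyl) dienol ether, a known base-free entry to 3,5-dioxo esters that leaves the α-stereocentre C8 untouched.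

Step 16
Reactants: 26 dioxo ester
Product: 28 bis-TIPS ether of the target, via hydroxypyranone 27 (not isolated)
Conditions: DBU (1.5 equiv), PhMe, rt; evaporate; Me2SO4 (1.2 equiv), K2CO3, acetone, rt
Reagents that add atoms: dimethyl sulfate, COS(=O)(=O)OC
Why: DBU-induced enol lactonisation of a 3,5-dioxo ester to the 4-hydroxy-2-pyranone followed by the customary Me2SO4/K2CO3 O-methylation at the 4-oxygen, with short exposure at room temperature to keep C8 from epimerising.

Step 17
Reactants: 28 bis-TIPS ether
Product: 29 target, (1R,6S,7S,8S)-7-(4-hydroxyphenyl)-1-[(E)-2-(4-hydroxyphenyl)ethenyl]-5-methoxy-8-(4-methoxy-2-oxo-2H-pyran-6-yl)-2-oxabicyclo[4.2.0]oct-4-en-3-one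
Conditions: Bu4NF (2.5 equiv), AcOH (2.5 equiv), THF, 0 °C
Reagents that add atoms: none
Why: Fluoride cleavage of the two aryl silyl ethers, buffered with acetic acid so that the phenoxides are protonated at once and lactone, pyranone and the four stereocentres remain untouched.

Compound list
1 | maleic anhydride | O=C1C=CC(=O)O1 | starting material
2 | acetylene | C#C | starting material
3 | meso-(1R,5S)-3-oxabicyclo[3.2.0]hept-6-ene-2,4-dione | O=C1OC(=O)[C@@H]2C=C[C@H]12 | intermediate
4 | (1S,2R)-2-(methoxycarbonyl)cyclobut-3-ene-1-carboxylic acid | COC(=O)[C@@H]1C=C[C@@H]1C(=O)O | intermediate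
5 | (1S,2R)-2-(hydroxymethyl)cyclobut-3-ene-1-carboxylic acid | OC[C@@H]1C=C[C@@H]1C(=O)O | intermediate
6 | (1S,5R)-3-oxabicyclo[3.2.0]hept-6-en-2-one | O=C1OC[C@@H]2C=C[C@H]12 | intermediate
7 | potassium enolate of 6 | [K+].[O-]C1=C2C=C[C@H]2CO1 | intermediate
8 | (1R,5S)-1-hydroxy-3-oxabicyclo[3.2.0]hept-6-en-2-one | O=C1OC[C@@H]2C=C[C@]12O | intermediate
9 | methyl malonyl chloride | COC(=O)CC(=O)Cl | starting material
10 | methyl (1R,5S)-2-oxo-3-oxabicyclo[3.2.0]hept-6-en-1-yl propanedioate | COC(=O)CC(=O)O[C@]2(C(=O)OC3)C=C[C@H]23 | intermediate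
11 | 4-hydroxyphenylboronic acid | OB(O)c1ccc(O)cc1 | starting material
12 | 4-(triisopropylsilyloxy)phenylboronic acid | OB(O)c1ccc(O[Si](C(C)C)(C(C)C)C(C)C)cc1 | intermediate
13 | cyclobutylrhodium alkyl (Rh on C5 α, aryl on C7 α; cod ligand not drawn) | COC(=O)CC(=O)O[C@]2(C(=O)OC3)[C@H]([Rh])[C@H](c1ccc(O[Si](C(C)C)(C(C)C)C(C)C)cc1)[C@H]23 | intermediate
14 | tricyclic keto bis-lactone | O=C1CC(=O)O[C@]2(C(=O)OC3)[C@H]1[C@H](c1ccc(O[Si](C(C)C)(C(C)C)C(C)C)cc1)[C@H]23 | intermediate
15 | 4-methoxy enol ether of 14 | COC1=CC(=O)O[C@]2(C(=O)OC3)[C@H]1[C@H](c1ccc(O[Si](C(C)C)(C(C)C)C(C)C)cc1)[C@H]23 | intermediate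
16 | lactol from 15 (anomeric mixture) | COC1=CC(=O)O[C@]2(C(O)OC3)[C@H]1[C@H](c1ccc(O[Si](C(C)C)(C(C)C)C(C)C)cc1)[C@H]23 | intermediate
17 | 4-hydroxybenzyl alcohol | OCc1ccc(O)cc1 | starting material
18 | diethyl (4-hydroxybenzyl)phosphonate | CCOP(=O)(Cc1ccc(O)cc1)OCC | intermediate
19 | diethyl [4-(triisopropylsilyloxy)benzyl]phosphonate | CCOP(=O)(Cc1ccc(O[Si](C(C)C)(C(C)C)C(C)C)cc1)OCC | intermediate
20 | potassium carbanion of 19 | [K+].CCOP(=O)([CH-]c1ccc(O[Si](C(C)C)(C(C)C)C(C)C)cc1)OCC | intermediate
21 | styryl alcohol (C8–CH2OH) | COC1=CC(=O)O[C@]2(/C=C/c3ccc(O[Si](C(C)C)(C(C)C)C(C)C)cc3)[C@H]1[C@H](c1ccc(O[Si](C(C)C)(C(C)C)C(C)C)cc1)[C@H]2CO | intermediate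
22 | C8 carboxylic acid | COC1=CC(=O)O[C@]2(/C=C/c3ccc(O[Si](C(C)C)(C(C)C)C(C)C)cc3)[C@H]1[C@H](c1ccc(O[Si](C(C)C)(C(C)C)C(C)C)cc1)[C@H]2C(=O)O | intermediate
23 | methyl acetoacetate | COC(=O)CC(C)=O | starting material
24 | 1-methoxy-1,3-bis(trimethylsilyloxy)buta-1,3-diene | COC(O[Si](C)(C)C)=CC(=C)O[Si](C)(C)C | intermediate
25 | C8 acid chloride | COC1=CC(=O)O[C@]2(/C=C/c3ccc(O[Si](C(C)C)(C(C)C)C(C)C)cc3)[C@H]1[C@H](c1ccc(O[Si](C(C)C)(C(C)C)C(C)C)cc1)[C@H]2C(=O)Cl | intermediate
26 | C8 3,5-dioxo ester | COC1=CC(=O)O[C@]2(/C=C/c3ccc(O[Si](C(C)C)(C(C)C)C(C)C)cc3)[C@H]1[C@H](c1ccc(O[Si](C(C)C)(C(C)C)C(C)C)cc1)[C@H]2C(=O)CC(=O)CC(=O)OC | intermediate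
27 | C8 4-hydroxy-2-oxo-2H-pyran-6-yl compound | COC1=CC(=O)O[C@]2(/C=C/c3ccc(O[Si](C(C)C)(C(C)C)C(C)C)cc3)[C@H]1[C@H](c1ccc(O[Si](C(C)C)(C(C)C)C(C)C)cc1)[C@H]2c1cc(O)cc(=O)o1 | intermediate
28 | bis-TIPS ether of the target, (1R,6S,7S,8S) | COC1=CC(=O)O[C@]2(/C=C/c3ccc(O[Si](C(C)C)(C(C)C)C(C)C)cc3)[C@H]1[C@H](c1ccc(O[Si](C(C)C)(C(C)C)C(C)C)cc1)[C@H]2c1cc(OC)cc(=O)o1 | intermediate
29 | CNP0228336.2, (1R,6S,7S,8S) | COC1=CC(=O)O[C@]2(/C=C/c3ccc(O)cc3)[C@H]1[C@H](c1ccc(O)cc1)[C@H]2c1cc(OC)cc(=O)o1 | target

Total step count: 17. Longest linear sequence: 13 steps (1–5, 7–9, 12, 13, 15–17).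

Steps most likely to fail

Step 7. The cyclobutyl–rhodium bond may be intercepted before it reaches the ester. Possible routes are protonation by the malonate CH2 or by water formed in the flask, 1,4-migration of rhodium to the ortho position of the new aryl ring, and β-acyloxy elimination. The malonate may also close on the neighbouring lactone carbonyl in a Dieckmann manner. The fallback builds the skeleton by the known photodimerisation of 6-styryl-2-pyranones.
- It sets out from phosphonate 19.
- SeO2 oxidation of commercial 4-methoxy-6-methyl-2H-pyran-2-one gives 4-methoxy-2-oxo-2H-pyran-6-carbaldehyde F1.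
- Horner–Wadsworth–Emmons reaction of 19 (NaH, THF) with F1 gives the (E)-styrylpyranone F2.
- Irradiation of F2 (λ > 350 nm, concentrated solution or crystalline film) brings about the crossed [2+2] cycloaddition between the ring C5=C6 bond of one molecule and the styryl C=C of another.
- The wanted regio- and diastereomer is separated by chromatography as the racemate.
- HPLC on a chiral phase removes the enantiomer of 28 F3. The route is rejoined at 28, before step 17.

Step 9. Hydride may fail to discriminate between the two lactones, or may carry the γ-lactone through to the diol. The fallback inverts steps 8 and 9 so that the six-membered ring is masked as its anion during reduction.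
- It sets out from 14, where NaH (1 equiv, THF, 0 °C) gives the sodium enolate F4, a delocalised vinylogous carboxylate inert to hydride.
- i-Bu2AlH (−78 °C) then reduces only the γ-lactone and gives, after buffered work-up, the keto-lactone lactol F5.
- O-Methylation of the far more acidic enol (Me2SO4, 1 equiv, K2CO3, acetone) rejoins the route at 16.

Step 12. The strongly basic carbanion may cause acyl migration or silyl loss, or may fail to engage the hindered and largely closed lactol. The fallback replaces the basic olefination by a non-basic two-step sequence.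
- It sets out from 16, where Takai olefination (CrCl2, CHI3, THF, 0 °C to rt) gives the (E)-vinyl iodide alcohol F6.
- Suzuki–Miyaura coupling of F6 with boronic acid 12 (Pd(PPh3)4, K3PO4, THF/H2O, rt) rejoins the route at 21.

Further compounds
F1 | step 7 | 4-methoxy-2-oxo-2H-pyran-6-carbaldehyde | O=Cc1cc(OC)cc(=O)o1
F2 | step 7 | 4-methoxy-6-[(E)-2-(4-triisopropylsilyloxyphenyl)ethenyl]-2H-pyran-2-one | COc1cc(/C=C/c2ccc(O[Si](C(C)C)(C(C)C)C(C)C)cc2)oc(=O)c1
F3 | step 7 | enantiomer of 28 | COC1=CC(=O)O[C@@]2(/C=C/c3ccc(O[Si](C(C)C)(C(C)C)C(C)C)cc3)[C@@H]1[C@@H](c1ccc(O[Si](C(C)C)(C(C)C)C(C)C)cc1)[C@@H]2c1cc(OC)cc(=O)o1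
F4 | step 9 | sodium enolate of 14 | [Na+].[O-]C1=CC(=O)O[C@]2(C(=O)OC3)[C@H]1[C@H](c1ccc(O[Si](C(C)C)(C(C)C)C(C)C)cc1)[C@H]23
F5 | step 9 | keto-lactone lactol (anomeric mixture) | O=C1CC(=O)O[C@]2(C(O)OC3)[C@H]1[C@H](c1ccc(O[Si](C(C)C)(C(C)C)C(C)C)cc1)[C@H]23
F6 | step 12 | (E)-vinyl iodide alcohol | COC1=CC(=O)O[C@]2(/C=C/I)[C@H]1[C@H](c1ccc(O[Si](C(C)C)(C(C)C)C(C)C)cc1)[C@H]2CO
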